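With the alkaloid numbered N1, C2 (CH3), C3 (OAc), C4, C5, C6 and the side chain C1'–C14', the atoms C6, C1', C2', C3' and C5 outline a latent cyclopentene, disconnected at C3'=C5. The C6 configuration is therefore banked in an (S)-cyclopent-2-enyl substituent on nitrogen. One ruthenium-catalysed metathesis cascade opens this carbocycle. It bonds C5 to C4 to create the piperidine ring (as its 4,5-alkene) and bonds C3' to C4' of dodec-11-en-2-one. Ring and complete chain arise together while C2, C3 and C6 stay untouched. The cascade substrate is a Cbz carbamate whose nitrogen carries the cyclopentenyl ring and a D-alanine-derived (2R,3R)-3-acetoxypent-4-en-2-yl arm.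

Key step: step 10

Assumption: the (R,R) antipode of the diphosphine in step 6 is taken to steer nitrogen to the allyl terminus that becomes (S)-C6, as it does for malonate and imide nucleophiles on cycloalkenyl esters; the (S,S) antipode is equally available should the sense prove opposite.

Step 1
Reactants: 1 D-alanine methyl ester hydrochloride
Product: 2 methyl (2R)-2-[(diphenylmethylidene)amino]propanoate
Conditions: Ph2C=NH (1.0 equiv), CH2Cl2, rt, 24 h; filtration
Reagents that add atoms: benzophenone imine, N=C(c1ccccc1)c1ccccc1
Why: Transimination of the amine salt with the diaryl ketimine proceeds under neutral conditions and is driven by precipitation of the ammonium salt, so the alanine stereocentre (future C2, R) is never enolised.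

Step 2
Reactants: 2 methyl (2R)-2-[(diphenylmethylidene)amino]propanoate; 3 vinylmagnesium bromide
Product: 5 (3R,4R)-4-[(diphenylmethylidene)amino]pent-1-en-3-ol, via aluminoxy acetal 4 (not isolated)
Conditions: i-Bu2AlH·i-Bu3Al (1:1, 1.1 equiv), CH2Cl2, -78 °C; then 3 (3 equiv, THF), -78 °C to rt; aq. NaHCO3; chromatography on Et3N-washed silica
Reagents that add atoms: none
Why: One-pot ester half-reduction and Grignard addition, in which 4 holds the aldehyde oxidation level at -78 °C without a free epimerisable aldehyde and, as it collapses, imine nitrogen and carbonyl oxygen sit in a five-membered metal chelate (Cram chelate model), so the vinyl group enters from the face bearing H rather than CH3 and sets C3 as R, syn (threo) to C2.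

Step 3
Reactants: 5 (3R,4R)-4-[(diphenylmethylidene)amino]pent-1-en-3-ol
Product: 6 (3R,4R)-4-aminopent-1-en-3-ol hydrochloride
Conditions: 1 M HCl, THF, rt; Et2O wash; aqueous phase concentrated
Reagents that add atoms: hydrogen chloride, Cl
Why: Mild acid hydrolysis of the ketimine frees the amine as a non-volatile salt while the ketone by-product is washed out with ether, and dilute acid at room temperature affects neither the allylic alcohol nor the two stereocentres.

Step 4
Reactants: 7 cyclopent-2-en-1-one
Product: 8 (±)-cyclopent-2-en-1-ol
Conditions: NaBH4, CeCl3·7H2O, MeOH, 0 °C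
Reagents that add atoms: none
Why: Luche reduction, in which CeCl3 activates the carbonyl group and hardens the hydride donor so that only 1,2-reduction occurs, and the racemic outcome is harmless because this stereocentre is erased in step 6.

Step 5
Reactants: 8 (±)-cyclopent-2-en-1-ol
Product: 9 (±)-cyclopent-2-en-1-yl methyl carbonate
Conditions: ClCO2Me, pyridine, CH2Cl2, 0 °C
Reagents that add atoms: methyl chloroformate, COC(=O)Cl
Why: Routine O-acylation with a chloroformate gives an allylic carbonate that ionises readily with zerovalent palladium and supplies its own base (methoxide) on ionisation.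

Step 6
Reactants: 6 (3R,4R)-4-aminopent-1-en-3-ol hydrochloride; 9 (±)-cyclopent-2-en-1-yl methyl carbonate (1.2 equiv)
Product: 10 (3R,4R)-4-{[(1S)-cyclopent-2-en-1-yl]amino}pent-1-en-3-ol
Conditions: Pd2(dba)3·CHCl3 (2.5 mol %), N,N'-[(1R,2R)-cyclohexane-1,2-diyl]bis[2-(diphenylphosphanyl)benzamide] (7.5 mol %), Et3N (1.2 equiv), CH2Cl2, 0 °C to rt
Reagents that add atoms: none
Why: Tsuji–Trost asymmetric allylic amination, in which both enantiomers of 9 ionise to one symmetrical η3-cyclopentenyl palladium cation and the chiral pocket of the diphosphine lets the primary amine attack (anti to the metal) only one of the two enantiotopic termini, setting C6 as S under catalyst control, while the free allylic alcohol of 6 does not ionise, the bulky secondary amine product does not allylate again, and any C6 epimer is a separable diastereomer.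

Step 7
Reactants: 10 (3R,4R)-4-{[(1S)-cyclopent-2-en-1-yl]amino}pent-1-en-3-ol
Product: 11 benzyl N-[(1S)-cyclopent-2-en-1-yl]-N-[(2R,3R)-3-hydroxypent-4-en-2-yl]carbamate
Conditions: CbzCl (1.3 equiv), NaHCO3, CH2Cl2/H2O, 0 °C to rt
Reagents that add atoms: benzyl chloroformate, O=C(Cl)OCc1ccccc1
Why: Schotten–Baumann carbamoylation, in which the di-sec-alkyl amine, though hindered, remains far more nucleophilic towards the reactive chloroformate than the secondary alcohol without an acyl-transfer catalyst, and the weak base avoids closure to an oxazolidinone.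

Step 8
Reactants: 11 benzyl N-[(1S)-cyclopent-2-en-1-yl]-N-[(2R,3R)-3-hydroxypent-4-en-2-yl]carbamate
Product: 12 benzyl N-[(2R,3R)-3-acetoxypent-4-en-2-yl]-N-[(1S)-cyclopent-2-en-1-yl]carbamate
Conditions: Ac2O, Et3N, DMAP (cat.), CH2Cl2, rt
Reagents that add atoms: acetic anhydride, CC(=O)OC(C)=O
Why: DMAP-catalysed acetylation occurs at oxygen with retention at C3 and installs the ester of the target only after step 6, so no ionisable allylic acetate ever meets zerovalent palladium.

Step 9
Reactants: 13 undec-10-enoic acid
Product: 15 dodec-11-en-2-one, via dilithium gem-diolate 14 (not isolated)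
Conditions: MeLi (2.1 equiv), Et2O, 0 °C to rt; inverse quench into ice-cold 1 M HCl
Reagents that add atoms: methyllithium, [Li]C
Why: Methyl ketone synthesis from a carboxylic acid with two equivalents of an organolithium (deprotonation, then carbonyl addition) stops at 14, which cannot collapse until the inverse acidic quench has destroyed excess reagent, so no tertiary alcohol should form and the remote terminal alkene is inert.

Step 10
Reactants: 12 benzyl N-[(2R,3R)-3-acetoxypent-4-en-2-yl]-N-[(1S)-cyclopent-2-en-1-yl]carbamate; 15 dodec-11-en-2-one (4 equiv)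
Product: 17 benzyl (2R,3R,6S)-3-acetoxy-2-methyl-6-[(3E)-13-oxotetradec-3-en-1-yl]-3,6-dihydro-2H-pyridine-1-carboxylate, via butenyl tetrahydropyridine 16 (not isolated)
Conditions: RuCl2(H2IMes)(=CH-C6H4-2-O-i-Pr) (second-generation Hoveyda–Grubbs catalyst, 2 × 5 mol %), 1,4-benzoquinone (10 mol %), CH2Cl2 (0.02 M in 12), 40 °C, slow argon sparge
Reagents that add atoms: none
Why: The reaction runs through ruthenium alkylidene/alkene [2+2] cycloadditions and cycloreversions: an alkylidene generated on the C4 vinyl group (or on 15) adds across the strained C3'=C5 bond, the metallacyclobutane opens the carbocycle, C4=C5 ends up inside the new ring, and the carbene left on C3' is released as the terminal alkene 16 or directly by 15, 16 then being capped by 15 with loss of ethylene. The closest known reaction type is ring-rearrangement metathesis of N-protected N-(but-3-enyl)cyclopent-2-enylamines to 1,2,3,6-tetrahydropyridines, run in tandem with cross metathesis. The one ring closed is the six-membered N1–C2–C3–C4=C5–C6 ring, by ring-closing metathesis that places the new alkene inside the ring while the five-membered carbocycle disappears. No stereocentre is formed, since C6 keeps its bonds to N1, H, C5 and C1' and C2 and C3 are spectators, so the configurations from steps 1, 2 and 6 are carried over and the E/Z mixture expected at C3'=C4' (drawn E) vanishes in step 11. The selectivity needed is the correct pairing of three alkenes: the planar carbamate and its two α-branched N-substituents compress the C4···C5 distance so that closure should outrun oligomerisation at this dilution, an opening in the wrong orientation that caps C5 is self-correcting because closure onto C4 expels 15 again, the excess of the fast-dimerising type 1 olefin 15 (its dimer reacts too) biases the otherwise statistical capping of C3', and the ring alkene flanked by C3 and C6 is too hindered to re-enter. The network is reversible and is driven to 17 by sweeping out ethylene and by the strain given up when the cyclopentene opens, while benzoquinone intercepts ruthenium hydrides that would migrate alkenes and falsify the chain length.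

Step 11
Reactants: 17 benzyl (2R,3R,6S)-3-acetoxy-2-methyl-6-[(3E)-13-oxotetradec-3-en-1-yl]-3,6-dihydro-2H-pyridine-1-carboxylate
Product: 18 benzyl (2R,3R,6S)-3-acetoxy-2-methyl-6-(13-oxotetradecyl)piperidine-1-carboxylate
Conditions: H2 (1 atm, stopped after uptake of 2 equiv), 5% Rh/Al2O3, EtOAc, rt
Reagents that add atoms: none
Why: Heterogeneous hydrogenation over rhodium saturates both disubstituted alkenes but has little tendency to form π-allyl species or to cleave benzylic C–O bonds, so the allylic C3 acetate, the allylic C6–N bond, the Cbz group and the ketone should persist, and no stereocentre is created.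

Step 12
Reactants: 18 benzyl (2R,3R,6S)-3-acetoxy-2-methyl-6-(13-oxotetradecyl)piperidine-1-carboxylate
Product: 20 (-)-3-O-acetylspectaline, via carbamic acid 19 (not isolated)
Conditions: H2 (1 atm), 10% Pd/C, EtOH, rt; filtration through Celite
Reagents that add atoms: none
Why: Hydrogenolysis of the benzyl carbamate gives 19, which decarboxylates spontaneously under neutral conditions; with no allylic C–O bond left the acetate is safe, and the amine flanked by the C2 and C6 substituents is too hindered at room temperature for O-to-N acetyl shift or reductive amination with the remote ketone.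

Compound list
1 | D-alanine methyl ester hydrochloride, methyl (2R)-2-aminopropanoate hydrochloride | C[C@@H](N)C(=O)OC.Cl | starting material
2 | methyl (2R)-2-[(diphenylmethylidene)amino]propanoate | C[C@@H](N=C(c1ccccc1)c1ccccc1)C(=O)OC | intermediate
3 | vinylmagnesium bromide | C=C[Mg]Br | starting material
4 | aluminoxy acetal, diisobutylaluminium (2R)-2-[(diphenylmethylidene)amino]-1-methoxypropan-1-olate (not isolated) | C[C@@H](N=C(c1ccccc1)c1ccccc1)C(OC)O[Al](CC(C)C)CC(C)C | intermediate
5 | (3R,4R)-4-[(diphenylmethylidene)amino]pent-1-en-3-ol (syn) | C=C[C@@H](O)[C@@H](C)N=C(c1ccccc1)c1ccccc1 | intermediate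
6 | (3R,4R)-4-aminopent-1-en-3-ol hydrochloride | C=C[C@@H](O)[C@@H](C)N.Cl | intermediate
7 | cyclopent-2-en-1-one | O=C1CCC=C1 | starting material
8 | (±)-cyclopent-2-en-1-ol | OC1CCC=C1 | intermediate
9 | (±)-cyclopent-2-en-1-yl methyl carbonate | COC(=O)OC1CCC=C1 | intermediate
10 | (3R,4R)-4-{[(1S)-cyclopent-2-en-1-yl]amino}pent-1-en-3-ol | C=C[C@@H](O)[C@@H](C)N[C@H]1CCC=C1 | intermediate
11 | benzyl N-[(1S)-cyclopent-2-en-1-yl]-N-[(2R,3R)-3-hydroxypent-4-en-2-yl]carbamate | C=C[C@@H](O)[C@@H](C)N(C(=O)OCc1ccccc1)[C@H]2CCC=C2 | intermediate
12 | benzyl N-[(2R,3R)-3-acetoxypent-4-en-2-yl]-N-[(1S)-cyclopent-2-en-1-yl]carbamate (key-step precursor) | C=C[C@@H](OC(C)=O)[C@@H](C)N(C(=O)OCc1ccccc1)[C@H]2CCC=C2 | intermediate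
13 | undec-10-enoic acid | C=CCCCCCCCCC(=O)O | starting material
14 | dilithium dodec-11-ene-2,2-diolate (not isolated) | C=CCCCCCCCCC(C)([O-])[O-].[Li+].[Li+] | intermediate
15 | dodec-11-en-2-one (isolated terminal alkene, non-conjugated methyl ketone) | CC(=O)CCCCCCCCC=C | intermediate
16 | benzyl (2R,3R,6S)-3-acetoxy-6-(but-3-en-1-yl)-2-methyl-3,6-dihydro-2H-pyridine-1-carboxylate (not isolated) | C=CCC[C@H]1C=C[C@@H](OC(C)=O)[C@@H](C)N1C(=O)OCc2ccccc2 | intermediate
17 | benzyl (2R,3R,6S)-3-acetoxy-2-methyl-6-[(3E)-13-oxotetradec-3-en-1-yl]-3,6-dihydro-2H-pyridine-1-carboxylate (key-step product) | CC(=O)CCCCCCCC/C=C/CC[C@H]1C=C[C@@H](OC(C)=O)[C@@H](C)N1C(=O)OCc2ccccc2 | intermediate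
18 | benzyl (2R,3R,6S)-3-acetoxy-2-methyl-6-(13-oxotetradecyl)piperidine-1-carboxylate | CC(=O)CCCCCCCCCCCC[C@H]1CC[C@@H](OC(C)=O)[C@@H](C)N1C(=O)OCc2ccccc2 | intermediate
19 | (2R,3R,6S)-3-acetoxy-2-methyl-6-(13-oxotetradecyl)piperidine-1-carboxylic acid (not isolated) | CC(=O)CCCCCCCCCCCC[C@H]1CC[C@@H](OC(C)=O)[C@@H](C)N1C(=O)O | intermediate
20 | (-)-3-O-acetylspectaline, (2R,3R,6S)-2-methyl-6-(13-oxotetradecyl)piperidin-3-yl acetate (all-cis) | CC(=O)CCCCCCCCCCCC[C@H]1CC[C@@H](OC(C)=O)[C@@H](C)N1 | target

Total step count: 12.
Longest linear sequence: 9 steps (1, 2, 3, 6, 7, 8, 10, 11, 12) from D-alanine methyl ester hydrochloride.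

Steps most likely to fail

Step 10.
- **Risk:** The three-alkene network may not funnel cleanly. Possible causes are intermolecular ring opening (oligomerisation), self-coupling of the ring-rearranged terminal alkene instead of capping by 15, and ruthenium-hydride alkene migration that alters the chain length.
- **Fallback:** It sets out from 12 and comes back at 17. The cascade is given up in favour of two separate two-alkene metatheses, with the chain offered as an internal olefin.
- Compound 12 is ring-rearranged alone under ethylene (1 atm) with RuCl2(PCy3)2(=CHPh) (first-generation Grubbs catalyst) at 0.01 M in CH2Cl2. Ethylene is then the only capping olefin, and 16 is isolated and purified.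
- Separately, 15 is self-metathesised neat under vacuum to (E)-docos-11-ene-2,21-dione F1.
- Then 16 and F1 (2 equiv) are cross-coupled at 0.2 M with RuCl2(H2IMes)(=CH-C6H4-2-O-i-Pr). The internal partner keeps the methylidene and ethylene levels low, and the 15 it releases is itself a competent partner. This should give 17.

Step 6.
- **Risk:** A bulky, chiral primary amine may discriminate poorly between the two allyl termini (mismatch with the ligand). Attack may also be slow enough for the product to re-ionise and lose its C6 configuration.
- **Fallback:** It sets out from 9 and comes back at 10. The union of the two halves is moved from the N–C6 bond to the N–C2 bond.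
- Carbonate 9 is aminated with phthalimide, the best-precedented nitrogen nucleophile for this catalyst system (Pd2(dba)3·CHCl3, same diphosphine, CH2Cl2, rt). This gives 2-[(1S)-cyclopent-2-en-1-yl]isoindoline-1,3-dione F2, which is expected to be crystalline and upgradable by recrystallisation.
- Hydrazinolysis (N2H4·H2O, EtOH, reflux under argon) gives (1S)-cyclopent-2-en-1-amine F3, handled as a CH2Cl2 solution.
- Methyl L-lactate is converted (Tf2O, 2,6-lutidine, CH2Cl2, -78 °C) into methyl (2S)-2-(trifluoromethylsulfonyloxy)propanoate F4.
- F3 displaces the triflate of F4 with clean SN2 inversion (i-Pr2NEt, CH2Cl2, -78 °C to rt) to give methyl (2R)-2-{[(1S)-cyclopent-2-en-1-yl]amino}propanoate F5.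
- One-pot half-reduction and vinylation as in step 2 follows (i-Bu2AlH, 2.2 equiv, the extra equivalent metalating N–H; then 3). It should proceed through an N–Al–O chelate to the syn amino alcohol 10.

Step 2.
- **Risk:** The THF that accompanies the Grignard reagent may erode chelate control and give poor facial selectivity at C3. Premature collapse of the acetal may also lead to over-reduction.
- **Fallback:** It sets out from 6, as the C3-epimeric mixture obtained by carrying unseparated 5 through step 3, and comes back at 6 as the single syn isomer. Kinetic facial control is replaced by a stereoconvergent correction under thermodynamic control.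
- N-Benzoylation (BzCl, NaHCO3, CH2Cl2/H2O) gives N-[(2R,3RS)-3-hydroxypent-4-en-2-yl]benzamide F6.
- Treatment with ClCO2Me, pyridine and DMAP gives (3RS,4R)-4-benzamidopent-1-en-3-yl methyl carbonate F7.
- Pd(PPh3)4 (5 mol %) and K2CO3 in MeCN at 60 °C ionise both epimers to interconverting π-allyl species, and the amide oxygen closes 5-exo. The vinyl oxazoline re-ionises under zerovalent palladium, so the mixture should settle on the more stable trans isomer, (4R,5R)-4-methyl-2-phenyl-5-vinyl-4,5-dihydro-1,3-oxazole F8.
- Hydrolysis (2 M HCl, THF, reflux) returns 6.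

Further compounds
F1 | step 10 | (E)-docos-11-ene-2,21-dione | CC(=O)CCCCCCCC/C=C/CCCCCCCCC(C)=O
F2 | step 6 | 2-[(1S)-cyclopent-2-en-1-yl]isoindoline-1,3-dione | O=C1c2ccccc2C(=O)N1[C@H]3CCC=C3
F3 | step 6 | (1S)-cyclopent-2-en-1-amine | N[C@H]1CCC=C1
F4 | step 6 | methyl (2S)-2-(trifluoromethylsulfonyloxy)propanoate | C[C@H](OS(=O)(=O)C(F)(F)F)C(=O)OC
F5 | step 6 | methyl (2R)-2-{[(1S)-cyclopent-2-en-1-yl]amino}propanoate | C[C@@H](N[C@H]1CCC=C1)C(=O)OC
F6 | step 2 | N-[(2R,3RS)-3-hydroxypent-4-en-2-yl]benzamide | C=CC(O)[C@@H](C)NC(=O)c1ccccc1
F7 | step 2 | (3RS,4R)-4-benzamidopent-1-en-3-yl methyl carbonate | C=CC(OC(=O)OC)[C@@H](C)NC(=O)c1ccccc1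
F8 | step 2 | (4R,5R)-4-methyl-2-phenyl-5-vinyl-4,5-dihydro-1,3-oxazole | C=C[C@H]1OC(c2ccccc2)=N[C@@H]1C
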